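## Retrosynthetic overview

- **Feature.** On ring A, the ether oxygen O1 (on C8a) and the ketone carbon C4 (on C4a) sit on neighbouring carbons, and C4a lies next to the oxygen-bearing C5. O1–C8a and C4a–C4 are therefore cut together, giving a C4a–C8a aryne and a chiral carboxylic acid that carries C2, C3, C4 and Cα.
- **Pyranone ring.** Before that cut, the ring is opened at O1–C2 (lactol to phenol plus aldehyde), and the aldehyde carbon C2 is traced back to a vinyl group on C3.
- **Acid.** C3 and Cα are set syn by an Evans aldol of the crotonyl imide dienolate with 4-(benzyloxy)benzaldehyde.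
- **Aryne precursor.** It comes from methyl 3,5-dihydroxy-4-methoxybenzoate by benzylation, C-methylation, exchange of the ester carbon for oxygen, bromination, retro-Brook shift and triflation.
- **Ring order.** Rings A and B are bought in. The pyranone ring is the only ring made, by lactol closure in the penultimate step, and C2 settles by equilibration.

Key step: step 13

Assumption: C2 is a hemiacetal carbon that equilibrates through the open hydroxy aldehyde, and the 2,3-trans (2S) form is taken as the favoured one, because both substituents can be pseudo-axial (anomeric stabilisation, no 1,3-diaxial partners since C4, C4a and C8a are sp2).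

## Route

Step 1
Reactants: 1 methyl 3,5-dihydroxy-4-methoxybenzoate
Product: 2 methyl 3,5-bis(benzyloxy)-4-methoxybenzoate
Conditions: BnBr, K2CO3, DMF, 60 °C
Reagents that add atoms: benzyl bromide, BrCc1ccccc1
Why: Williamson ether synthesis: carbonate deprotonates both phenols, which displace bromide from benzyl bromide, and the benzyl ethers later leave under neutral hydrogenolysis.

Step 2
Reactants: 2 methyl 3,5-bis(benzyloxy)-4-methoxybenzoate
Product: 3 methyl 3,5-bis(benzyloxy)-2-bromo-4-methoxybenzoate
Conditions: NBS, MeCN, 0 °C → rt, dark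
Reagents that add atoms: N-bromosuccinimide, O=C1CCC(=O)N1Br
Why: Electrophilic aromatic bromination: the two open ring positions are equivalent, each is ortho to one benzyloxy group and para to the other, the first bromine slows a second substitution, and the dark polar medium suppresses radical attack at the benzylic CH2 groups.

Step 3
Reactants: 3 methyl 3,5-bis(benzyloxy)-2-bromo-4-methoxybenzoate
Product: 4 methyl 3,5-bis(benzyloxy)-4-methoxy-2-methylbenzoate
Conditions: MeB(OH)2, Pd(OAc)2, SPhos, K3PO4, toluene/H2O, 100 °C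
Reagents that add atoms: methylboronic acid, CB(O)O
Why: Suzuki–Miyaura coupling: the bulky electron-rich biaryl phosphine allows zerovalent palladium to insert into the doubly ortho-substituted C–Br bond, and methylboronic acid then delivers the future C8 methyl group.

Step 4
Reactants: 4 methyl 3,5-bis(benzyloxy)-4-methoxy-2-methylbenzoate
Product: 5 [3,5-bis(benzyloxy)-4-methoxy-2-methylphenyl]methanol
Conditions: LiAlH4, THF, 0 °C; H2O/aq NaOH work-up
Reagents that add atoms: none
Why: Hydride reduction of the ester to the primary alcohol, to which the aryl ethers are inert.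

Step 5
Reactants: 5 [3,5-bis(benzyloxy)-4-methoxy-2-methylphenyl]methanol
Product: 6 3,5-bis(benzyloxy)-4-methoxy-2-methylbenzaldehyde
Conditions: activated MnO2, CH2Cl2, rt
Reagents that add atoms: none
Why: Activated MnO2 oxidises benzylic alcohols selectively and stops at the aldehyde.

Step 6
Reactants: 6 3,5-bis(benzyloxy)-4-methoxy-2-methylbenzaldehyde
Product: 8 3,5-bis(benzyloxy)-4-methoxy-2-methylphenol, via aryl formate 7 (not isolated)
Conditions: mCPBA, CH2Cl2, 0 °C → rt, bicarbonate wash; then K2CO3 (cat.), MeOH, rt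
Reagents that add atoms: 3-chloroperoxybenzoic acid, OOC(=O)c1cccc(Cl)c1
Why: Baeyer–Villiger oxidation of Dakin type: in the Criegee adduct the electron-rich aryl group (para methoxy, ortho methyl) migrates in preference to hydrogen, and carbonate-catalysed methanolysis of formate 7 frees the oxygen that becomes O1.

Step 7
Reactants: 8 3,5-bis(benzyloxy)-4-methoxy-2-methylphenol
Product: 9 3,5-bis(benzyloxy)-2-bromo-4-methoxy-6-methylphenol
Conditions: NBS, CH2Cl2, −78 → 0 °C
Reagents that add atoms: N-bromosuccinimide, O=C1CCC(=O)N1Br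
Why: Electrophilic aromatic bromination at the only C–H left on ring A, which is ortho to the free phenol, so that no regiochemical choice arises.

Step 8
Reactants: 9 3,5-bis(benzyloxy)-2-bromo-4-methoxy-6-methylphenol
Product: 12 3,5-bis(benzyloxy)-4-methoxy-2-methyl-6-(trimethylsilyl)phenyl trifluoromethanesulfonate, via O-trimethylsilyl ether 10 (not isolated), via lithium phenoxide 11 (not isolated)
Conditions: HMDS, THF, 65 °C, evaporate; n-BuLi, THF, −100 → −78 °C; Tf2O, −100 °C → rt
Reagents that add atoms: hexamethyldisilazane, C[Si](C)(C)N[Si](C)(C)C; trifluoromethanesulfonic anhydride, O=S(=O)(OS(=O)(=O)C(F)(F)F)C(F)(F)F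
Why: Standard one-flask route to ortho-silylaryl triflates: O-silylation, bromine–lithium exchange (much faster at −100 °C than deprotonation of the benzylic CH2 groups), retro-Brook 1,3-shift of silicon from oxygen to the carbanion driven by formation of phenoxide 11, and O-sulfonylation with Tf2O.

Step 9
Reactants: 13 (S)-4-benzyl-1,3-oxazolidin-2-one; 14 (E)-but-2-enoyl chloride (crotonyl chloride)
Product: 16 (S)-4-benzyl-3-[(E)-but-2-enoyl]-1,3-oxazolidin-2-one, via N-lithio oxazolidinone 15 (not isolated)
Conditions: n-BuLi, THF, −78 °C; then 14, −78 → 0 °C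
Reagents that add atoms: none
Why: N-Acylation of the lithiated Evans auxiliary with the acid chloride at low temperature, which keeps the E double bond in place.

Step 10
Reactants: 16 (S)-4-benzyl-3-[(E)-but-2-enoyl]-1,3-oxazolidin-2-one; 17 4-(benzyloxy)benzaldehyde
Product: 20 (4S)-4-benzyl-3-[(2S)-2-{(S)-[4-(benzyloxy)phenyl](hydroxy)methyl}but-3-enoyl]-1,3-oxazolidin-2-one, via boron dienolate 18 (not isolated), via boron aldolate 19 (not isolated)
Conditions: Bu2BOTf, Et3N, CH2Cl2, −78 → 0 °C; 17, −78 → 0 °C; pH 7 buffer, MeOH, 30% H2O2, 0 °C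
Reagents that add atoms: none
Why: Evans syn aldol reaction: Bu2BOTf and Et3N remove a γ proton to give the Z(O) boron dienolate 18, which reacts at its α carbon through a Zimmerman–Traxler chair on the face turned away from the benzyl group of the (S)-auxiliary, and this sets C3 and Cα together as the (2S,3S) syn pair.

Step 11
Reactants: 20 aldol adduct
Product: 21 (4S)-4-benzyl-3-[(2S)-2-{(S)-[4-(benzyloxy)phenyl](triisopropylsilyloxy)methyl}but-3-enoyl]-1,3-oxazolidin-2-one
Conditions: TIPSOTf, 2,6-lutidine, CH2Cl2, 0 °C → rt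
Reagents that add atoms: triisopropylsilyl trifluoromethanesulfonate, CC(C)[Si](OS(=O)(=O)C(F)(F)F)(C(C)C)C(C)C
Why: Silylation of the hindered secondary alcohol with the silyl triflate and a non-nucleophilic base; the triisopropylsilyl ether blocks retro-aldol cleavage and should withstand CsF in step 13.

Step 12
Reactants: 21 silylated imide
Product: 23 (2S)-2-{(S)-[4-(benzyloxy)phenyl](triisopropylsilyloxy)methyl}but-3-enoic acid (the syn 2-vinyl acid), via peroxy acid 22 (not isolated)
Conditions: LiOH, 30% H2O2, THF/H2O, 0 °C; aq Na2SO3; dilute HCl to pH 3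
Reagents that add atoms: hydrogen peroxide (acting as LiOOH), OO
Why: Hydroperoxide cleavage of the imide: the small, weakly basic LiOOH attacks the exocyclic carbonyl even in hindered imides, does not deprotonate C3, and sulfite reduces peroxy acid 22 to the acid.

Step 13
Reactants: 12 3,5-bis(benzyloxy)-4-methoxy-2-methyl-6-(trimethylsilyl)phenyl trifluoromethanesulfonate; 23 (2S)-2-{(S)-[4-(benzyloxy)phenyl](triisopropylsilyloxy)methyl}but-3-enoic acid
Product: 28 (2S)-1-[2,4-bis(benzyloxy)-6-hydroxy-3-methoxy-5-methylphenyl]-2-{(S)-[4-(benzyloxy)phenyl](triisopropylsilyloxy)methyl}but-3-en-1-one, via caesium carboxylate 24 (not isolated), via ring A aryne 25 (not isolated), via aryl caesium ester 26 (not isolated), via caesium phenoxide 27 (not isolated)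
Conditions: 23 (1.3 equiv), Cs2CO3 (0.65 equiv), MeOH, rt, evaporate, toluene azeotrope; 12, CsF (3 equiv), THF (0.02 mol/L), sealed tube, 90 °C; AcOH, 0 °C
Reagents that add atoms: none
Why: Fluoride attacks the trimethylsilyl group of 12 and triflate leaves, which gives the C4a–C8a aryne 25; the carboxylate oxygen of 24 adds at C8a, and the aryl anion of 26 at C4a attacks the neighbouring ester carbonyl through a four-membered tetrahedral intermediate that opens to the ortho-acyl phenoxide 27, so that O1–C8a and C4a–C4 form in one operation. The closest known reaction type is the insertion of arynes into the C–O bond of carboxylic acids to give ortho-hydroxyaryl ketones. No ring closes and no stereocentre is made: C3 and Cα come from 23, whose carboxylate cannot enolise, and the ketone is born as a phenoxide (a vinylogous carboxylate) that should resist a second deprotonation at C3 until the acetic acid quench. The step needs regioselective addition to an unsymmetrical aryne, and the inductively withdrawing 5-benzyloxy group should secure it, since it distorts the aryne so that C8a is the electrophilic terminus and the charge builds up at C4a, an effect expected to outweigh the steric demand of the C8 methyl group. It also needs the acyl shift to outrun protonation of 26, which is why the dry caesium salt and high dilution replace the free acid, so that no acidic proton is present.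

Step 14
Reactants: 28 silylated hydroxyaryl vinyl ketone
Product: 29 (2S)-1-[2,4-bis(benzyloxy)-6-hydroxy-3-methoxy-5-methylphenyl]-2-{(S)-[4-(benzyloxy)phenyl](hydroxy)methyl}but-3-en-1-one
Conditions: HF·pyridine, pyridine, THF, 0 °C → rt
Reagents that add atoms: none
Why: Fluoride-driven Si–O cleavage in a weakly acidic buffered medium, which avoids the basic conditions that would start retro-aldol cleavage or move the vinyl double bond into conjugation, and which is placed here so that the acid-sensitive lactol never meets HF.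

Step 15
Reactants: 29 hydroxy vinyl ketone
Product: 32 (2S,3R)-5,7-bis(benzyloxy)-3-{(S)-[4-(benzyloxy)phenyl](hydroxy)methyl}-2-hydroxy-6-methoxy-8-methylchroman-4-one, via vicinal diol 30 (not isolated), via keto aldehyde 31 (not isolated)
Conditions: OsO4 (2 mol%), NaIO4, THF/pH 7 phosphate buffer, 0 °C
Reagents that add atoms: osmium tetroxide (oxygen carrier), O=[Os](=O)(=O)=O; sodium periodate (terminal oxygen source), [Na+].[O-]I(=O)(=O)=O
Why: Lemieux–Johnson cleavage: OsO4 dihydroxylates the only alkene, periodate cleaves diol 30 to keto aldehyde 31, and O1, the only free phenol, closes the pyranone ring on the aldehyde (6-exo-trig hemiacetalisation) before C3 should enolise in the cold amine-free medium, while C2 settles by equilibration as the 2,3-trans (2S) lactol with both substituents pseudo-axial and the hydroxyl anomerically stabilised.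

Step 16
Reactants: 32 tribenzyl lactol
Product: 33 (2S,3R)-2,5,7-trihydroxy-3-[(S)-hydroxy(4-hydroxyphenyl)methyl]-6-methoxy-8-methylchroman-4-one (CNP0141808.1)
Conditions: H2 (1 atm), 10% Pd/C, EtOAc, rt, stopped after uptake of three equivalents
Reagents that add atoms: none
Why: Catalytic hydrogenolysis of the three aryl benzyl ethers in a neutral aprotic solvent, where these ethers should be cleaved faster than the benzylic Cα–OH is lost or the doubly ortho-substituted hydrogen-bonded ketone is reduced, and where neither acid nor base is present to dehydrate the lactol or epimerise C3; C2 remains free to re-equilibrate to the 2,3-trans form.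

## Compound list

1 | methyl 3,5-dihydroxy-4-methoxybenzoate | COC(=O)c1cc(O)c(OC)c(O)c1 | starting material
2 | methyl 3,5-bis(benzyloxy)-4-methoxybenzoate | COC(=O)c1cc(OCc2ccccc2)c(OC)c(OCc2ccccc2)c1 | intermediate
3 | methyl 3,5-bis(benzyloxy)-2-bromo-4-methoxybenzoate | COC(=O)c1cc(OCc2ccccc2)c(OC)c(OCc2ccccc2)c1Br | intermediate
4 | methyl 3,5-bis(benzyloxy)-4-methoxy-2-methylbenzoate | COC(=O)c1cc(OCc2ccccc2)c(OC)c(OCc2ccccc2)c1C | intermediate
5 | [3,5-bis(benzyloxy)-4-methoxy-2-methylphenyl]methanol | OCc1cc(OCc2ccccc2)c(OC)c(OCc2ccccc2)c1C | intermediate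
6 | 3,5-bis(benzyloxy)-4-methoxy-2-methylbenzaldehyde | O=Cc1cc(OCc2ccccc2)c(OC)c(OCc2ccccc2)c1C | intermediate
7 | 3,5-bis(benzyloxy)-4-methoxy-2-methylphenyl formate | O=COc1cc(OCc2ccccc2)c(OC)c(OCc2ccccc2)c1C | intermediate
8 | 3,5-bis(benzyloxy)-4-methoxy-2-methylphenol | Oc1cc(OCc2ccccc2)c(OC)c(OCc2ccccc2)c1C | intermediate
9 | 3,5-bis(benzyloxy)-2-bromo-4-methoxy-6-methylphenol | Oc1c(Br)c(OCc2ccccc2)c(OC)c(OCc2ccccc2)c1C | intermediate
10 | [3,5-bis(benzyloxy)-2-bromo-4-methoxy-6-methylphenoxy]trimethylsilane | C[Si](C)(C)Oc1c(Br)c(OCc2ccccc2)c(OC)c(OCc2ccccc2)c1C | intermediate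
11 | lithium 3,5-bis(benzyloxy)-4-methoxy-2-methyl-6-(trimethylsilyl)phenoxide | [Li+].[O-]c1c([Si](C)(C)C)c(OCc2ccccc2)c(OC)c(OCc2ccccc2)c1C | intermediate
12 | 3,5-bis(benzyloxy)-4-methoxy-2-methyl-6-(trimethylsilyl)phenyl trifluoromethanesulfonate (triflate carbon = future C8a, silyl carbon = future C4a) | COc1c(OCc2ccccc2)c(C)c(OS(=O)(=O)C(F)(F)F)c([Si](C)(C)C)c1OCc1ccccc1 | intermediate
13 | (S)-4-benzyl-1,3-oxazolidin-2-one | O=C1N[C@@H](Cc2ccccc2)CO1 | starting material
14 | (E)-but-2-enoyl chloride | C/C=C/C(Cl)=O | starting material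
15 | lithium salt of 13 (N-lithio oxazolidinone) | [Li+].O=C1[N-][C@@H](Cc2ccccc2)CO1 | intermediate
16 | (S)-4-benzyl-3-[(E)-but-2-enoyl]-1,3-oxazolidin-2-one | C/C=C/C(=O)N1[C@@H](Cc2ccccc2)COC1=O | intermediate
17 | 4-(benzyloxy)benzaldehyde | O=Cc1ccc(OCc2ccccc2)cc1 | starting material
18 | dibutylboron Z(O)-dienolate of 16 | C=C/C=C(\OB(CCCC)CCCC)N1[C@@H](Cc2ccccc2)COC1=O | intermediate
19 | dibutylboron aldolate of 20 | O=C1OC[C@H](Cc2ccccc2)N1C(=O)[C@H]([C@H](OB(CCCC)CCCC)c1ccc(OCc2ccccc2)cc1)C=C | intermediate
20 | (4S)-4-benzyl-3-[(2S)-2-{(S)-[4-(benzyloxy)phenyl](hydroxy)methyl}but-3-enoyl]-1,3-oxazolidin-2-one | O=C1OC[C@H](Cc2ccccc2)N1C(=O)[C@H]([C@H](O)c1ccc(OCc2ccccc2)cc1)C=C | intermediate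
21 | (4S)-4-benzyl-3-[(2S)-2-{(S)-[4-(benzyloxy)phenyl](triisopropylsilyloxy)methyl}but-3-enoyl]-1,3-oxazolidin-2-one | O=C1OC[C@H](Cc2ccccc2)N1C(=O)[C@H]([C@H](O[Si](C(C)C)(C(C)C)C(C)C)c1ccc(OCc2ccccc2)cc1)C=C | intermediate
22 | (2S)-2-{(S)-[4-(benzyloxy)phenyl](triisopropylsilyloxy)methyl}but-3-eneperoxoic acid | OOC(=O)[C@H]([C@H](O[Si](C(C)C)(C(C)C)C(C)C)c1ccc(OCc2ccccc2)cc1)C=C | intermediate
23 | (2S)-2-{(S)-[4-(benzyloxy)phenyl](triisopropylsilyloxy)methyl}but-3-enoic acid | OC(=O)[C@H]([C@H](O[Si](C(C)C)(C(C)C)C(C)C)c1ccc(OCc2ccccc2)cc1)C=C | intermediate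
24 | caesium salt of 23 | [Cs+].[O-]C(=O)[C@H]([C@H](O[Si](C(C)C)(C(C)C)C(C)C)c1ccc(OCc2ccccc2)cc1)C=C | intermediate
25 | 3,5-bis(benzyloxy)-4-methoxy-6-methyl-1,2-didehydrobenzene (C4a–C8a aryne) | CC1=C(OCc2ccccc2)C(OC)=C(OCc2ccccc2)C#C1 | intermediate
26 | aryl ester of 23 bound through O1–C8a, with the caesium carbanion at C4a | COc1c(OCc2ccccc2)c(C)c(OC(=O)[C@H]([C@H](O[Si](C(C)C)(C(C)C)C(C)C)c2ccc(OCc3ccccc3)cc2)C=C)[c-]c1OCc1ccccc1.[Cs+] | intermediate
27 | caesium phenoxide of 28 | [Cs+].COc1c(OCc2ccccc2)c(C)c([O-])c(c1OCc1ccccc1)C(=O)[C@H]([C@H](O[Si](C(C)C)(C(C)C)C(C)C)c1ccc(OCc2ccccc2)cc1)C=C | intermediate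
28 | (2S)-1-[2,4-bis(benzyloxy)-6-hydroxy-3-methoxy-5-methylphenyl]-2-{(S)-[4-(benzyloxy)phenyl](triisopropylsilyloxy)methyl}but-3-en-1-one | COc1c(OCc2ccccc2)c(C)c(O)c(c1OCc1ccccc1)C(=O)[C@H]([C@H](O[Si](C(C)C)(C(C)C)C(C)C)c1ccc(OCc2ccccc2)cc1)C=C | intermediate
29 | (2S)-1-[2,4-bis(benzyloxy)-6-hydroxy-3-methoxy-5-methylphenyl]-2-{(S)-[4-(benzyloxy)phenyl](hydroxy)methyl}but-3-en-1-one | COc1c(OCc2ccccc2)c(C)c(O)c(c1OCc1ccccc1)C(=O)[C@H]([C@H](O)c1ccc(OCc2ccccc2)cc1)C=C | intermediate
30 | 1,2-diol from dihydroxylation of the vinyl group of 29 (C3 and Cα as in 29, new carbinol carbon as a mixture) | COc1c(OCc2ccccc2)c(C)c(O)c(c1OCc1ccccc1)C(=O)[C@H]([C@H](O)c1ccc(OCc2ccccc2)cc1)C(O)CO | intermediate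
31 | open keto aldehyde (formyl group in place of the vinyl group of 29) | COc1c(OCc2ccccc2)c(C)c(O)c(c1OCc1ccccc1)C(=O)[C@H]([C@H](O)c1ccc(OCc2ccccc2)cc1)C=O | intermediate
32 | (2S,3R)-5,7-bis(benzyloxy)-3-{(S)-[4-(benzyloxy)phenyl](hydroxy)methyl}-2-hydroxy-6-methoxy-8-methylchroman-4-one | COc1c(OCc3ccccc3)c(C)c2c(c1OCc1ccccc1)C(=O)[C@H]([C@H](O)c1ccc(OCc3ccccc3)cc1)[C@@H](O)O2 | intermediate
33 | (2S,3R)-2,5,7-trihydroxy-3-[(S)-hydroxy(4-hydroxyphenyl)methyl]-6-methoxy-8-methylchroman-4-one | COc1c(O)c(C)c2c(c1O)C(=O)[C@H]([C@H](O)c1ccc(O)cc1)[C@@H](O)O2 | target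

## Step count and risks

Total step count: 16.
Longest linear sequence: 12 (steps 1–8 and 13–16). The acid branch (steps 9–12) joins at step 13.

**Step 13 (aryne insertion).**
- The aryl anion may be protonated before the acyl shift, either by traces of water or by proton transfer from the neighbouring benzylic CH2 of the 5-benzyloxy group.
- The carboxylate may add at the wrong aryne terminus because of the C8 methyl group.
- Heat and fluoride may move the vinyl double bond into conjugation or epimerise C3.
- The fallback sets out from bromophenol 9 and acid 23 and returns at ketone 28. Steglich esterification (EDC·HCl, DMAP, CH2Cl2, 0 °C) would give the 2-bromoaryl ester F1. Bromine–lithium exchange (n-BuLi, THF/Et2O, −100 °C) would place the carbanion at C4a directly beside the ester. This starts the same O-to-C acyl shift as a halogen–metal-exchange-induced anionic Fries rearrangement, at low temperature, without fluoride and with the regiochemistry fixed by the bromine. An acetic acid quench would deliver 28.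

**Step 15 (oxidative cleavage and lactol closure).**
- The transient keto aldehyde may enolise, with epimerisation at C3.
- The lactol may lose water towards the aromatic pyranone.
- The free β-hydroxy ketone may undergo retro-aldol cleavage in the aqueous medium.
- Periodate may oxidise the electron-rich para-methoxy phenol.
- The fallback sets out from 29 and returns at 32. Ozonolysis (O3, CH2Cl2, −78 °C, stopped at a dye end point) would convert the vinyl group into its peroxidic adduct, drawn as the secondary ozonide F2. PPh3 (−78 °C → rt) would reduce this to the aldehyde in an aprotic medium free of buffer and periodate, where O1 closes the lactol 32.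

**Step 16 (global hydrogenolysis).**
- The benzylic Cα–O bond may be hydrogenolysed once the para phenol of ring B is free.
- The lactol may dehydrate on the catalyst support during a slow debenzylation at the hindered C5 and C7 positions.
- The fallback sets out from 28 and returns at 33, and keeps the silyl ether to the end. Lemieux–Johnson cleavage of 28 (as in step 15) would give the silylated lactol F3. Hydrogenolysis (H2, Pd/C, EtOAc) would give the silylated triphenol lactol F4, in which the bulky triisopropylsilyl group shields the Cα–O bond from the catalyst. HF·pyridine buffered with excess pyridine (THF, 0 °C) would then free the Cα hydroxyl to give 33.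

## Further compounds

F1 | step 13 | 3,5-bis(benzyloxy)-2-bromo-4-methoxy-6-methylphenyl (2S)-2-{(S)-[4-(benzyloxy)phenyl](triisopropylsilyloxy)methyl}but-3-enoate | COc1c(OCc2ccccc2)c(C)c(OC(=O)[C@H]([C@H](O[Si](C(C)C)(C(C)C)C(C)C)c2ccc(OCc3ccccc3)cc2)C=C)c(Br)c1OCc1ccccc1
F2 | step 15 | secondary ozonide of 29 (1,2,4-trioxolan-3-yl in place of the vinyl group, trioxolane carbon unassigned) | COc1c(OCc2ccccc2)c(C)c(O)c(c1OCc1ccccc1)C(=O)[C@H]([C@H](O)c1ccc(OCc2ccccc2)cc1)C1OCOO1
F3 | step 16 | (2S,3R)-5,7-bis(benzyloxy)-3-{(S)-[4-(benzyloxy)phenyl](triisopropylsilyloxy)methyl}-2-hydroxy-6-methoxy-8-methylchroman-4-one | COc1c(OCc3ccccc3)c(C)c2c(c1OCc1ccccc1)C(=O)[C@H]([C@H](O[Si](C(C)C)(C(C)C)C(C)C)c1ccc(OCc3ccccc3)cc1)[C@@H](O)O2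
F4 | step 16 | (2S,3R)-2,5,7-trihydroxy-3-{(S)-(4-hydroxyphenyl)(triisopropylsilyloxy)methyl}-6-methoxy-8-methylchroman-4-one | COc1c(O)c(C)c2c(c1O)C(=O)[C@H]([C@H](O[Si](C(C)C)(C(C)C)C(C)C)c1ccc(O)cc1)[C@@H](O)O2
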